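**Retrosynthetic overview**
1. Ring C is the only ring built and is closed last. The O1–C2 bond forms by acid-triggered addition–elimination of a freed ring A phenol onto an enaminone, in the same pot that removes all MOM groups.
2. C2 is a one-carbon unit (DMF dimethyl acetal) placed on a deoxybenzoin, which comes from a β-keto ester by dealkoxycarbonylation.
3. Key disconnection C3–C4: intermolecular aldol addition of the lithium enolate of the ring B arylacetate to the ring A aldehyde, then oxidation of the carbinol.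
4. Ring B ester: 3,4,5-trimethoxyphenylacetic acid → triol → diphenylmethylene ketal (one OH left free) → allyl ether → Claisen rearrangement to the only free ortho carbon (fixes C2') → O-methylation → ketal-to-MOM swap → cross metathesis (allyl to prenyl).
5. Ring A aldehyde: phloroglucinol → tris-MOM ether → ortho-lithiation/DMF. Rings A and B are bought as benzene rings.

Assumption: the target SMILES has no stereocentre and no E/Z-stereogenic alkene, so the compound is achiral and no asymmetric step is needed. The transient stereocentres in 6, 17, 18 and 19 are uncontrolled and are erased later.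

**Step 1**
Reactants: 1 3,4,5-trimethoxyphenylacetic acid
Product: 3 methyl 2-(3,4,5-trihydroxyphenyl)acetate, via 3,4,5-trihydroxyphenylacetic acid 2 (not isolated)
Conditions: BBr3 (4.5 equiv), CH2Cl2, −78 °C to rt, 14 h; then MeOH, reflux, 3 h
Reagents that add atoms: methanol, CO
Why: BBr3 cleaves all three aryl methyl ethers (Lewis-acid ether cleavage), and the HBr released on the methanol quench catalyses Fischer esterification of the unhindered arylacetic acid, so the polar, air-sensitive acid need not be isolated.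

**Step 2**
Reactants: 3 methyl 2-(3,4,5-trihydroxyphenyl)acetate
Product: 4 methyl 2-(7-hydroxy-2,2-diphenyl-1,3-benzodioxol-5-yl)acetate
Conditions: Ph2CCl2 (1.1 equiv), Ph2O, 175 °C, 30 min, N2
Reagents that add atoms: dichlorodiphenylmethane, ClC(Cl)(c1ccccc1)c1ccccc1
Why: Only two adjacent phenols can bridge the Ph2C unit into a five-membered ring, so ketalisation of the symmetric pyrogallol unit (catechol diphenylmethylene ketal formation) leaves exactly one flanking OH free.

**Step 3**
Reactants: 4 methyl 2-(7-hydroxy-2,2-diphenyl-1,3-benzodioxol-5-yl)acetate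
Product: 5 methyl 2-(7-allyloxy-2,2-diphenyl-1,3-benzodioxol-5-yl)acetate
Conditions: allyl bromide (1.3 equiv), K2CO3 (2 equiv), acetone, reflux, 6 h
Reagents that add atoms: allyl bromide, C=CCBr
Why: This is a Williamson ether synthesis on the only free phenol, and K2CO3 is far too weak to enolise the arylacetate.

**Step 4**
Reactants: 5 methyl 2-(7-allyloxy-2,2-diphenyl-1,3-benzodioxol-5-yl)acetate
Product: 7 methyl 2-(6-allyl-7-hydroxy-2,2-diphenyl-1,3-benzodioxol-5-yl)acetate, via ortho-allyl cyclohexadienone 6 (not isolated)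
Conditions: PhNEt2, 205 °C, sealed tube, Ar, 8 h
Reagents that add atoms: none
Why: In this aromatic Claisen rearrangement ([3,3]-sigmatropic shift, then tautomerisation) one ortho carbon carries the ketal oxygen, so the allyl group goes to C6, the carbon between the oxygen and the acetate side chain, as the target requires.

**Step 5**
Reactants: 7 methyl 2-(6-allyl-7-hydroxy-2,2-diphenyl-1,3-benzodioxol-5-yl)acetate
Product: 8 methyl 2-(6-allyl-7-methoxy-2,2-diphenyl-1,3-benzodioxol-5-yl)acetate
Conditions: MeI (2 equiv), K2CO3 (2 equiv), DMF, rt, 12 h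
Reagents that add atoms: iodomethane, CI
Why: Williamson O-methylation of the newly released phenol installs the single methoxy group next to the allyl group.

**Step 6**
Reactants: 8 methyl 2-(6-allyl-7-methoxy-2,2-diphenyl-1,3-benzodioxol-5-yl)acetate
Product: 9 methyl 2-(2-allyl-4,5-dihydroxy-3-methoxyphenyl)acetate
Conditions: AcOH/H2O 4:1, reflux, 4 h
Reagents that add atoms: none
Why: Acid-catalysed ketal hydrolysis proceeds through the doubly benzylic oxocarbenium ion, while the terminal alkene (no ortho OH to cyclise onto) and the methyl ester tolerate hot aqueous acetic acid.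

**Step 7**
Reactants: 9 methyl 2-(2-allyl-4,5-dihydroxy-3-methoxyphenyl)acetate
Product: 10 methyl 2-[2-allyl-3-methoxy-4,5-bis(methoxymethoxy)phenyl]acetate
Conditions: MOMCl (3 equiv), i-Pr2NEt (4 equiv), CH2Cl2, 0 °C to rt, 12 h
Reagents that add atoms: chloromethyl methyl ether, COCCl
Why: O-alkylation with the oxocarbenium-type electrophile (MOM protection) under amine base leaves the ester untouched and gives groups that later come off under acid mild enough for a prenyl group.

**Step 8**
Reactants: 10 methyl 2-[2-allyl-3-methoxy-4,5-bis(methoxymethoxy)phenyl]acetate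
Product: 11 methyl 2-[3-methoxy-4,5-bis(methoxymethoxy)-2-(3-methylbut-2-enyl)phenyl]acetate
Conditions: 2-methyl-2-butene (30 equiv), second-generation Grubbs catalyst RuCl2(=CHPh)(PCy3)(H2IMes) (3 mol %), CH2Cl2, 40 °C, sealed tube, 12 h
Reagents that add atoms: 2-methyl-2-butene, CC=C(C)C
Why: Olefin cross metathesis of a terminal allyl arene with excess 2-methyl-2-butene transfers the isopropylidene unit, is driven by loss of propene, and the trisubstituted product does not re-enter the cycle.

**Step 9**
Reactants: 12 phloroglucinol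
Product: 13 1,3,5-tris(methoxymethoxy)benzene
Conditions: NaH (3.6 equiv), MOMCl (3.6 equiv), DMF, 0 °C to rt, 6 h
Reagents that add atoms: chloromethyl methyl ether, COCCl
Why: Exhaustive O-alkylation of the triphenoxide with the hard electrophile MOMCl in DMF (Williamson-type MOM protection) favours O- over C-attack.

**Step 10**
Reactants: 13 1,3,5-tris(methoxymethoxy)benzene
Product: 15 2,4,6-tris(methoxymethoxy)benzaldehyde, via 2,4,6-tris(methoxymethoxy)phenyllithium 14 (not isolated)
Conditions: n-BuLi (1.1 equiv), TMEDA (1.1 equiv), THF, 0 °C, 1 h; DMF (3 equiv), 0 °C to rt; H2O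
Reagents that add atoms: N,N-dimethylformamide, CN(C)C=O
Why: In this directed ortho-lithiation all three ring hydrogens are equivalent and each is flanked by two chelating OMOM groups, so DMF formylation gives a single aldehyde.

**Step 11**
Reactants: 11 methyl 2-[3-methoxy-4,5-bis(methoxymethoxy)-2-(3-methylbut-2-enyl)phenyl]acetate; 15 2,4,6-tris(methoxymethoxy)benzaldehyde
Product: 17 methyl 3-hydroxy-2-[3-methoxy-4,5-bis(methoxymethoxy)-2-(3-methylbut-2-enyl)phenyl]-3-[2,4,6-tris(methoxymethoxy)phenyl]propanoate (racemic syn/anti mixture), via lithium ester enolate 16 (not isolated)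
Conditions: LiN(i-Pr)2 (1.1 equiv, commercial solution), THF, −78 °C, 45 min; 15 (1.15 equiv), −78 °C, 2 h; AcOH (1.2 equiv), −78 °C
Reagents that add atoms: none
Why: Intermolecular aldol addition of a fully preformed ester enolate to a non-enolisable aldehyde forms the C3–C4 bond, the cold acidic quench prevents retro-aldol, and the two uncontrolled stereocentres are both erased in steps 12 to 14.

**Step 12**
Reactants: 17 the aldol adduct
Product: 18 methyl 2-[3-methoxy-4,5-bis(methoxymethoxy)-2-(3-methylbut-2-enyl)phenyl]-3-oxo-3-[2,4,6-tris(methoxymethoxy)phenyl]propanoate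
Conditions: Dess–Martin periodinane (1.3 equiv), CH2Cl2, 0 °C to rt, 2 h
Reagents that add atoms: none
Why: Dess–Martin oxidation converts the benzylic carbinol to the ketone under essentially neutral conditions that cause no retro-aldol and leave the prenyl alkene and the MOM acetals untouched.

**Step 13**
Reactants: 18 the β-keto ester
Product: 20 2-[3-methoxy-4,5-bis(methoxymethoxy)-2-(3-methylbut-2-enyl)phenyl]-1-[2,4,6-tris(methoxymethoxy)phenyl]ethanone, via lithium beta-keto carboxylate 19 (not isolated)
Conditions: LiCl (3 equiv), H2O (3 equiv), DMSO, 135 °C, 4 h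
Reagents that add atoms: none
Why: In this Krapcho dealkoxycarbonylation chloride demethylates the activated ester by SN2 attack, and the β-keto carboxylate loses CO2 under near-neutral conditions that suit acetals and alkene.

**Step 14**
Reactants: 20 the deoxybenzoin
Product: 21 3-(dimethylamino)-2-[3-methoxy-4,5-bis(methoxymethoxy)-2-(3-methylbut-2-enyl)phenyl]-1-[2,4,6-tris(methoxymethoxy)phenyl]prop-2-en-1-one (E/Z not assigned)
Conditions: Me2NCH(OMe)2 (10 equiv), toluene, 110 °C, 16 h
Reagents that add atoms: N,N-dimethylformamide dimethyl acetal, COC(OC)N(C)C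
Why: The doubly activated benzylic methylene condenses with the amide acetal (enaminone formation) without added base or acid and supplies C2 at the correct oxidation level.

**Step 15**
Reactants: 21 the enaminone
Product: 23 3-[4,5-dihydroxy-3-methoxy-2-(3-methylbut-2-enyl)phenyl]-5,7-dihydroxychromen-4-one (target), via MOM-free enaminone 22 (not isolated)
Conditions: HCl (1.25 M in MeOH), 50 °C, 3 h
Reagents that add atoms: none
Why: Acetal methanolysis frees the phenols, and either of the two equivalent ortho phenols of ring A closes ring C by oxa-Michael addition and loss of dimethylamine; the prenyl group has no ortho OH to cyclise onto and survives dilute methanolic acid.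

**Compound list**
1 | 3,4,5-trimethoxyphenylacetic acid | COc1cc(CC(=O)O)cc(OC)c1OC | starting material
2 | 3,4,5-trihydroxyphenylacetic acid (not isolated) | OC(=O)Cc1cc(O)c(O)c(O)c1 | intermediate
3 | methyl 2-(3,4,5-trihydroxyphenyl)acetate | COC(=O)Cc1cc(O)c(O)c(O)c1 | intermediate
4 | methyl 2-(7-hydroxy-2,2-diphenyl-1,3-benzodioxol-5-yl)acetate | COC(=O)Cc1cc(O)c2OC(c3ccccc3)(c3ccccc3)Oc2c1 | intermediate
5 | methyl 2-(7-allyloxy-2,2-diphenyl-1,3-benzodioxol-5-yl)acetate | COC(=O)Cc1cc(OCC=C)c2OC(c3ccccc3)(c3ccccc3)Oc2c1 | intermediate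
6 | methyl 2-(6-allyl-7-oxo-2,2-diphenyl-6,7-dihydro-1,3-benzodioxol-5-yl)acetate (racemic dienone, not isolated) | COC(=O)CC1=CC2=C(OC(c3ccccc3)(c3ccccc3)O2)C(=O)C1CC=C | intermediate
7 | methyl 2-(6-allyl-7-hydroxy-2,2-diphenyl-1,3-benzodioxol-5-yl)acetate | COC(=O)Cc1cc2OC(c3ccccc3)(c3ccccc3)Oc2c(O)c1CC=C | intermediate
8 | methyl 2-(6-allyl-7-methoxy-2,2-diphenyl-1,3-benzodioxol-5-yl)acetate | COC(=O)Cc1cc2OC(c3ccccc3)(c3ccccc3)Oc2c(OC)c1CC=C | intermediate
9 | methyl 2-(2-allyl-4,5-dihydroxy-3-methoxyphenyl)acetate | COC(=O)Cc1cc(O)c(O)c(OC)c1CC=C | intermediate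
10 | methyl 2-[2-allyl-3-methoxy-4,5-bis(methoxymethoxy)phenyl]acetate | COC(=O)Cc1cc(OCOC)c(OCOC)c(OC)c1CC=C | intermediate
11 | methyl 2-[3-methoxy-4,5-bis(methoxymethoxy)-2-(3-methylbut-2-enyl)phenyl]acetate (fragment B) | COC(=O)Cc1cc(OCOC)c(OCOC)c(OC)c1CC=C(C)C | intermediate
12 | phloroglucinol | Oc1cc(O)cc(O)c1 | starting material
13 | 1,3,5-tris(methoxymethoxy)benzene | COCOc1cc(OCOC)cc(OCOC)c1 | intermediate
14 | 2,4,6-tris(methoxymethoxy)phenyllithium (not isolated) | [Li]c1c(OCOC)cc(OCOC)cc1OCOC | intermediate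
15 | 2,4,6-tris(methoxymethoxy)benzaldehyde (fragment A) | O=Cc1c(OCOC)cc(OCOC)cc1OCOC | intermediate
16 | lithium enolate of ester 11 (geometry not assigned, not isolated) | [Li+].COC([O-])=Cc1cc(OCOC)c(OCOC)c(OC)c1CC=C(C)C | intermediate
17 | methyl 3-hydroxy-2-[3-methoxy-4,5-bis(methoxymethoxy)-2-(3-methylbut-2-enyl)phenyl]-3-[2,4,6-tris(methoxymethoxy)phenyl]propanoate (racemic syn/anti mixture) | COC(=O)C(C(O)c1c(OCOC)cc(OCOC)cc1OCOC)c1cc(OCOC)c(OCOC)c(OC)c1CC=C(C)C | intermediate
18 | methyl 2-[3-methoxy-4,5-bis(methoxymethoxy)-2-(3-methylbut-2-enyl)phenyl]-3-oxo-3-[2,4,6-tris(methoxymethoxy)phenyl]propanoate (racemic, enolisable) | COC(=O)C(C(=O)c1c(OCOC)cc(OCOC)cc1OCOC)c1cc(OCOC)c(OCOC)c(OC)c1CC=C(C)C | intermediate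
19 | lithium 2-[3-methoxy-4,5-bis(methoxymethoxy)-2-(3-methylbut-2-enyl)phenyl]-3-oxo-3-[2,4,6-tris(methoxymethoxy)phenyl]propanoate (not isolated) | [Li+].[O-]C(=O)C(C(=O)c1c(OCOC)cc(OCOC)cc1OCOC)c1cc(OCOC)c(OCOC)c(OC)c1CC=C(C)C | intermediate
20 | 2-[3-methoxy-4,5-bis(methoxymethoxy)-2-(3-methylbut-2-enyl)phenyl]-1-[2,4,6-tris(methoxymethoxy)phenyl]ethanone | O=C(Cc1cc(OCOC)c(OCOC)c(OC)c1CC=C(C)C)c1c(OCOC)cc(OCOC)cc1OCOC | intermediate
21 | 3-(dimethylamino)-2-[3-methoxy-4,5-bis(methoxymethoxy)-2-(3-methylbut-2-enyl)phenyl]-1-[2,4,6-tris(methoxymethoxy)phenyl]prop-2-en-1-one (E/Z not assigned) | CN(C)C=C(C(=O)c1c(OCOC)cc(OCOC)cc1OCOC)c1cc(OCOC)c(OCOC)c(OC)c1CC=C(C)C | intermediate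
22 | 3-(dimethylamino)-2-[4,5-dihydroxy-3-methoxy-2-(3-methylbut-2-enyl)phenyl]-1-(2,4,6-trihydroxyphenyl)prop-2-en-1-one (not isolated) | CN(C)C=C(C(=O)c1c(O)cc(O)cc1O)c1cc(O)c(O)c(OC)c1CC=C(C)C | intermediate
23 | 3-[4,5-dihydroxy-3-methoxy-2-(3-methylbut-2-enyl)phenyl]-5,7-dihydroxychromen-4-one (achiral) | COc1c(O)c(O)cc(-c2coc3cc(O)cc(O)c3c2=O)c1CC=C(C)C | target

**Totals**
Total step count: 15. Longest linear sequence: 13 (steps 1–8, then 11–15). Steps 9–10 form the two-step side branch.

**Three steps most likely to fail**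

Step 11. The aldehyde is electron-rich and di-ortho-substituted, and the enolate carries an ortho-prenyl aryl group, so the addition may stall or revert. The fallback sets out from 15 (with 11) and comes back at 18. Aldehyde 15 is oxidised with NaClO2/NaH2PO4/2-methyl-2-butene in t-BuOH–H2O to 2,4,6-tris(methoxymethoxy)benzoic acid F1. This acid is activated with 1,1'-carbonyldiimidazole in THF to 1-[2,4,6-tris(methoxymethoxy)benzoyl]imidazole F2. F2 is then added at −78 °C to enolate 16, made from 11 with 2.1 equiv LiN(i-Pr)2. This crossed Claisen condensation becomes irreversible through deprotonation of the product. It gives 18 directly, so steps 11 and 12 are both replaced.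

Step 14. The methylene of 20 sits between two crowded aryl units and may resist condensation with the amide acetal. The fallback sets out from 17 and comes back at 23, and it uses the ester carbon itself as C2. LiAlH4 in THF at 0 °C reduces 17 to 2-[3-methoxy-4,5-bis(methoxymethoxy)-2-(3-methylbut-2-enyl)phenyl]-1-[2,4,6-tris(methoxymethoxy)phenyl]propane-1,3-diol F3. Double Swern oxidation ((COCl)2, DMSO, Et3N, −78 °C) then gives 2-[3-methoxy-4,5-bis(methoxymethoxy)-2-(3-methylbut-2-enyl)phenyl]-3-oxo-3-[2,4,6-tris(methoxymethoxy)phenyl]propanal F4, which is largely enolised. Methanolic HCl at 50 °C removes the MOM groups and closes ring C by cyclodehydration to 23. No one-carbon unit has to be introduced at the hindered carbon.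

Step 4. At 205 °C para migration through the blocked ortho carbon or loss of material could compete. The fallback sets out from 4 and comes back at 7, and it replaces the sigmatropic shift with direct C-alkylation. NaH (1.0 equiv) in toluene converts 4 into sodium 6-(2-methoxy-2-oxoethyl)-2,2-diphenyl-1,3-benzodioxol-4-olate F5. Heating this contact ion pair with allyl bromide (1.2 equiv) in toluene at reflux favours ortho C-allylation at the single free ortho carbon and gives 7. Any O-allyl ether 5 formed alongside is separable and can be recycled.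

**Further compounds**
F1 | step 11 | 2,4,6-tris(methoxymethoxy)benzoic acid | OC(=O)c1c(OCOC)cc(OCOC)cc1OCOC
F2 | step 11 | 1-[2,4,6-tris(methoxymethoxy)benzoyl]imidazole | O=C(n1ccnc1)c1c(OCOC)cc(OCOC)cc1OCOC
F3 | step 14 | 2-[3-methoxy-4,5-bis(methoxymethoxy)-2-(3-methylbut-2-enyl)phenyl]-1-[2,4,6-tris(methoxymethoxy)phenyl]propane-1,3-diol (racemic diastereomer mixture) | OCC(C(O)c1c(OCOC)cc(OCOC)cc1OCOC)c1cc(OCOC)c(OCOC)c(OC)c1CC=C(C)C
F4 | step 14 | 2-[3-methoxy-4,5-bis(methoxymethoxy)-2-(3-methylbut-2-enyl)phenyl]-3-oxo-3-[2,4,6-tris(methoxymethoxy)phenyl]propanal | O=CC(C(=O)c1c(OCOC)cc(OCOC)cc1OCOC)c1cc(OCOC)c(OCOC)c(OC)c1CC=C(C)C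
F5 | step 4 | sodium 6-(2-methoxy-2-oxoethyl)-2,2-diphenyl-1,3-benzodioxol-4-olate | [Na+].[O-]c1cc(CC(=O)OC)cc2OC(c3ccccc3)(c3ccccc3)Oc12
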